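**Retrosynthetic overview**

1. Feature: in the meso target the arm carbons C3a (on C3) and C4a (on C4) sit cis on adjacent carbons of the oxolane ring and trans to the cis aryl groups on C2 and C5. They are the two carbons of a ketene unit added to the open face of a C3=C4 double bond, with the C3a–C4a bond cut afterwards.
2. Target ⇐ debenzylation and acetylation of the cis-diol ⇐ cis acid–aldehyde ⇐ C3a–C4a scission (silyl enol ether ozonolysis) of a cyclobutanone fused on C3–C4.
3. Cyclobutanone ⇐ dichloroketene [2+2] on cis-2,5-diaryl-2,5-dihydrofuran, forming C3–C3a and C4–C4a.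
4. Dihydrofuran ⇐ Mitsunobu cyclodehydration of the (Z)-ene-1,4-diol ⇐ ynediol ⇐ aryl propargylic alcohol + 3,4-bis(benzyloxy)benzaldehyde ⇐ the same aldehyde + ethynylmagnesium bromide.
5. Ring order: oxolane ring first (as the 2,5-dihydrofuran), cyclobutanone ring second, and that ring is opened again.

Key step: step 5

Remark: the target is a meso compound (2R,3S,4R,5S; aryls cis, arms cis, arms trans to aryls), so the chiral intermediates 3 and 10 to 14 are carried as racemates and the SMILES of 10 to 14 show one enantiomer.

**Route**

Step 1
Reactants: 1 3,4-bis(benzyloxy)benzaldehyde; 2 ethynylmagnesium bromide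
Product: 3 1-[3,4-bis(benzyloxy)phenyl]prop-2-yn-1-ol (racemic)
Conditions: 2 (0.5 M in THF, 1.3 equiv), THF, 0 °C to rt; sat. aq NH4Cl
Reagents that add atoms: none
Why: Grignard 1,2-addition of the ethynyl anion to a non-enolisable aromatic aldehyde forms the first C–C bond and leaves the terminal alkyne C–H for the second coupling; any symmetrical ynediol formed through disproportionation of the reagent is the product of step 2 and does no harm.

Step 2
Reactants: 3 1-[3,4-bis(benzyloxy)phenyl]prop-2-yn-1-ol; 1 3,4-bis(benzyloxy)benzaldehyde
Product: 5 1,4-bis[3,4-bis(benzyloxy)phenyl]but-2-yne-1,4-diol (meso and racemic diastereomers together), via dilithiated propargylic alcohol 4 (not isolated)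
Conditions: n-BuLi (2.05 equiv), THF, −78 °C to −30 °C; 1 (1.05 equiv), THF, −78 °C to 0 °C; sat. aq NH4Cl
Reagents that add atoms: none
Why: Double deprotonation (O–H, then the alkyne C–H) gives the lithium alkoxide–lithium acetylide, whose sp carbanion adds to the aldehyde (acetylide 1,2-addition); the new carbinol centre forms without control from the remote one, so a near-statistical mixture of meso and racemic diol is expected and is carried on.

Step 3
Reactants: 5 the ynediol mixture
Product: 6 (Z)-1,4-bis[3,4-bis(benzyloxy)phenyl]but-2-ene-1,4-diol (same diastereomer mixture)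
Conditions: H2 (1 atm), Pd/CaCO3 poisoned with Pb(OAc)2, quinoline, EtOAc, rt, stopped after one equivalent of H2
Reagents that add atoms: none
Why: Lindlar semihydrogenation delivers both hydrogens to one face of the alkyne on the poisoned palladium surface and so gives the Z-alkene, while the deactivated catalyst should leave the benzyl ethers and the benzylic alcohols alone.

Step 4
Reactants: 6 the (Z)-enediol mixture
Product: 7 cis-2,5-bis[3,4-bis(benzyloxy)phenyl]-2,5-dihydrofuran (meso)
Conditions: PPh3, DIAD, THF, 0 °C to rt, under argon; chromatography on Et3N-washed SiO2 and crystallisation to remove the trans isomer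
Reagents that add atoms: none
Why: In this Mitsunobu cyclodehydration the oxyphosphonium of one carbinol is displaced 5-exo-tet by the other hydroxyl, so invertive closure turns the racemic diol into the cis and the meso diol into the trans dihydrofuran; no further control is exerted, and the meso cis isomer is separated from the racemic trans isomer (one peak against two on a chiral stationary phase would tell them apart).

Step 5
Reactants: 7 cis-2,5-bis[3,4-bis(benzyloxy)phenyl]-2,5-dihydrofuran; 8 trichloroacetyl chloride
Product: 10 7,7-dichloro-2,4-bis[3,4-bis(benzyloxy)phenyl]-3-oxabicyclo[3.2.0]heptan-6-one (cis-fused; both aryls on the face opposite the cyclobutanone; racemic), via dichloroketene 9 (not isolated)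
Conditions: 8 (slow addition by syringe pump), Zn–Cu couple, Et2O/DME, ultrasound, 15–20 °C; filtration, cold aq NaHCO3
Reagents that add atoms: none
Why: Zinc removes two chlorines from trichloroacetyl chloride to give dichloroketene 9, whose central carbon is attacked by the C3=C4 π bond of 7 in a concerted but asynchronous [π2s+π2a] ketene–alkene cycloaddition (C3–C3a leading, C4–C4a closing), the closest known reaction type being dichloroketene addition to cyclopentenes and other cis-disubstituted cyclic alkenes. The four-membered ring closes by suprafacial addition to the alkene, so the ring fusion is cis and C3a and C4a end on the same face. The two new stereocentres C3 and C4 are fixed by the face of attack alone: the cis aryl groups on C2 and C5 cover one face of the nearly flat dihydrofuran, so the ketene should come in over the face that carries only the two hydrogens and both new C–C bonds end trans to the aryls. Regiochemistry is not an issue, because the two orientations on the mirror-symmetric alkene give the two enantiomers of 10, which later converge on the meso target. The selectivity that matters is facial, secured by the substrate, together with chemoselectivity for the C=C bond over the ring oxygen and the ionisable allylic benzylic C–O bonds, which is served by binding the ZnCl2 formed with DME, by slow addition and by a temperature at or below 20 °C.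

Step 6
Reactants: 10 the dichlorocyclobutanone
Product: 11 2,4-bis[3,4-bis(benzyloxy)phenyl]-3-oxabicyclo[3.2.0]heptan-6-one (same relative configuration; racemic)
Conditions: Zn dust, AcOH, rt
Reagents that add atoms: none
Why: Reductive dechlorination of an α,α-dichloroketone by zinc goes through the zinc enolate, which acetic acid protonates; the ring-fusion centres cannot epimerise because only the cis-fused bicyclo[3.2.0] skeleton is accessible, and the benzyl ethers are inert.

Step 7
Reactants: 11 the cyclobutanone
Product: 12 6-(trimethylsilyloxy)-2,4-bis[3,4-bis(benzyloxy)phenyl]-3-oxabicyclo[3.2.0]hept-6-ene (racemic)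
Conditions: TMSCl, LiN(iPr)2, THF, −78 °C (in situ quench); Et3N, pentane, filtration
Reagents that add atoms: chlorotrimethylsilane, C[Si](C)(C)Cl
Why: Kinetic enolisation with immediate O-silylation takes the proton from the unhindered CH2 (C4a), because the other enolate would place a double bond at the ring fusion (C3) of the strained bicycle; the silyl enol ether therefore marks the C3a–C4a bond for cleavage, and the enolate that would have the ring oxygen as a β leaving group is not formed.

Step 8
Reactants: 12 the silyl enol ether
Product: 14 4-formyl-2,5-bis[3,4-bis(benzyloxy)phenyl]oxolane-3-carboxylic acid (aryls cis; acid and formyl cis to each other and trans to the aryls; racemic; in equilibrium with its bicyclic hydroxy-lactone), via methoxy hydroperoxide silyl ester 13 (not isolated)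
Conditions: O3/O2, CH2Cl2/MeOH, NaHCO3, −78 °C, Sudan Red 7B as end-point indicator; Me2S, −78 °C to rt; aqueous work-up; crude product used directly
Reagents that add atoms: ozone, [O-][O+]=O (methanol, CO, enters only intermediate 13 and is lost again)
Why: Ozonolysis of the electron-rich silyl enol ether should be much faster than attack on the alkoxyarenes, and Criegee fragmentation gives the silyl ester at C3a and a carbonyl oxide at C4a that methanol traps; Me2S reduces the hydroperoxide to the aldehyde, and under these neutral conditions C3 and C4 are untouched, the cis acid–aldehyde being held as the cis-fused lactol.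

Step 9
Reactants: 14 the acid–aldehyde
Product: 15 [2,5-bis[3,4-bis(benzyloxy)phenyl]oxolane-3,4-diyl]dimethanol (meso; 2R,3S,4R,5S)
Conditions: LiAlH4, THF, 0 °C to 40 °C; Fieser work-up (H2O, aq NaOH, H2O)
Reagents that add atoms: none
Why: Hydride reduction takes the aldehyde (or lactol) and the carboxylic acid to the two primary alcohols; the aldehyde is reduced at once at 0 °C, so epimerisation at C4 and β-elimination of the ring oxygen should not compete, and the two arms become identical, which restores the mirror plane.

Step 10
Reactants: 15 the diol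
Product: 16 [2,5-bis[3,4-bis(benzyloxy)phenyl]oxolane-3,4-diyl]dimethyl diacetate (meso)
Conditions: Ac2O, pyridine, DMAP (cat.), CH2Cl2, rt
Reagents that add atoms: acetic anhydride, CC(=O)OC(C)=O
Why: DMAP-catalysed acylation of two unhindered primary alcohols is routine and touches no stereocentre.

Step 11
Reactants: 16 the tetrabenzyl diacetate
Product: 17 CNP0416169.1, [(2R,3S,4R,5S)-2,5-bis(3,4-dihydroxyphenyl)oxolane-3,4-diyl]dimethyl diacetate (meso)
Conditions: H2 (1 atm), Pd/C, EtOAc/EtOH, rt, stopped after four equivalents of H2; work-up under argon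
Reagents that add atoms: none
Why: Catalytic hydrogenolysis cleaves aryl benzyl ethers much faster than the benzylic dialkyl ether C–O bonds of the oxolane, and the neutral medium leaves the acetates in place; stopping at the calculated uptake guards against ring opening.

**Compound list**

1 | 3,4-bis(benzyloxy)benzaldehyde | O=Cc1ccc(OCc2ccccc2)c(OCc2ccccc2)c1 | starting material
2 | ethynylmagnesium bromide | C#C[Mg]Br | starting material
3 | 1-[3,4-bis(benzyloxy)phenyl]prop-2-yn-1-ol, racemic (carbinol centre left open) | C#CC(O)c1ccc(OCc2ccccc2)c(OCc2ccccc2)c1 | intermediate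
4 | lithium 1-[3,4-bis(benzyloxy)phenyl]-3-lithioprop-2-yn-1-olate (dilithiated 3) | [Li]C#CC(O[Li])c1ccc(OCc2ccccc2)c(OCc2ccccc2)c1 | intermediate
5 | 1,4-bis[3,4-bis(benzyloxy)phenyl]but-2-yne-1,4-diol, meso and racemic diastereomers (carbinol centres left open) | OC(C#CC(O)c1ccc(OCc2ccccc2)c(OCc2ccccc2)c1)c1ccc(OCc2ccccc2)c(OCc2ccccc2)c1 | intermediate
6 | (Z)-1,4-bis[3,4-bis(benzyloxy)phenyl]but-2-ene-1,4-diol, same diastereomer mixture | OC(/C=C\C(O)c1ccc(OCc2ccccc2)c(OCc2ccccc2)c1)c1ccc(OCc2ccccc2)c(OCc2ccccc2)c1 | intermediate
7 | cis-2,5-bis[3,4-bis(benzyloxy)phenyl]-2,5-dihydrofuran (meso) | C1=C[C@@H](c3ccc(OCc4ccccc4)c(OCc4ccccc4)c3)O[C@H]1c1ccc(OCc2ccccc2)c(OCc2ccccc2)c1 | intermediate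
8 | trichloroacetyl chloride | O=C(Cl)C(Cl)(Cl)Cl | starting material
9 | dichloroketene | O=C=C(Cl)Cl | intermediate
10 | 7,7-dichloro-2,4-bis[3,4-bis(benzyloxy)phenyl]-3-oxabicyclo[3.2.0]heptan-6-one, cis-fused, aryls anti to the cyclobutanone, racemic | O=C2[C@@H]1[C@H](C2(Cl)Cl)[C@@H](c3ccc(OCc4ccccc4)c(OCc4ccccc4)c3)O[C@H]1c1ccc(OCc2ccccc2)c(OCc2ccccc2)c1 | intermediate
11 | 2,4-bis[3,4-bis(benzyloxy)phenyl]-3-oxabicyclo[3.2.0]heptan-6-one, same relative configuration, racemic | O=C2[C@@H]1[C@H](C2)[C@@H](c3ccc(OCc4ccccc4)c(OCc4ccccc4)c3)O[C@H]1c1ccc(OCc2ccccc2)c(OCc2ccccc2)c1 | intermediate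
12 | 6-(trimethylsilyloxy)-2,4-bis[3,4-bis(benzyloxy)phenyl]-3-oxabicyclo[3.2.0]hept-6-ene, racemic | C[Si](C)(C)OC=2[C@@H]1[C@H](C=2)[C@@H](c3ccc(OCc4ccccc4)c(OCc4ccccc4)c3)O[C@H]1c1ccc(OCc2ccccc2)c(OCc2ccccc2)c1 | intermediate
13 | trimethylsilyl 4-[hydroperoxy(methoxy)methyl]-2,5-bis[3,4-bis(benzyloxy)phenyl]oxolane-3-carboxylate, peroxy acetal carbon undefined, racemic | C[Si](C)(C)OC(=O)[C@@H]1[C@H](C(OC)OO)[C@@H](c3ccc(OCc4ccccc4)c(OCc4ccccc4)c3)O[C@H]1c1ccc(OCc2ccccc2)c(OCc2ccccc2)c1 | intermediate
14 | 4-formyl-2,5-bis[3,4-bis(benzyloxy)phenyl]oxolane-3-carboxylic acid, aryls cis, arms cis and trans to aryls, racemic | OC(=O)[C@@H]1[C@H](C=O)[C@@H](c3ccc(OCc4ccccc4)c(OCc4ccccc4)c3)O[C@H]1c1ccc(OCc2ccccc2)c(OCc2ccccc2)c1 | intermediate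
15 | [(2R,3S,4R,5S)-2,5-bis[3,4-bis(benzyloxy)phenyl]oxolane-3,4-diyl]dimethanol (meso) | OC[C@@H]1[C@H](CO)[C@@H](c3ccc(OCc4ccccc4)c(OCc4ccccc4)c3)O[C@H]1c1ccc(OCc2ccccc2)c(OCc2ccccc2)c1 | intermediate
16 | [(2R,3S,4R,5S)-2,5-bis[3,4-bis(benzyloxy)phenyl]oxolane-3,4-diyl]dimethyl diacetate (meso) | CC(=O)OC[C@@H]1[C@H](COC(C)=O)[C@@H](c3ccc(OCc4ccccc4)c(OCc4ccccc4)c3)O[C@H]1c1ccc(OCc2ccccc2)c(OCc2ccccc2)c1 | intermediate
17 | CNP0416169.1, [(2R,3S,4R,5S)-2,5-bis(3,4-dihydroxyphenyl)oxolane-3,4-diyl]dimethyl diacetate (meso) | CC(=O)OC[C@@H]1[C@H](COC(C)=O)[C@@H](c2ccc(O)c(O)c2)O[C@H]1c1ccc(O)c(O)c1 | target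

**Totals**

Total step count: 11. Longest linear sequence: 11 steps, from aldehyde 1 to target 17.

**Steps most likely to fail**

Step 5 (key cycloaddition). The C3=C4 bond is flanked by two substituted carbons and is inductively deactivated by the ring oxygen, so the cycloaddition may be slow enough for ketene oligomerisation to win. The ketene may also acylate the ring oxygen, and the ZnCl2 formed may ionise the allylic benzylic C2–O and C5–O bonds, leading to ring opening, cis/trans scrambling or oxidation to the furan. The fallback replaces the ketene by a more electrophilic, zinc-free two-carbon partner and sets out from 7. The keteniminium salt made from N,N-dimethylacetamide, Tf2O and 2,4,6-collidine in 1,2-dichloroethane should add across C3=C4 from the same open face (Ghosez keteniminium [2+2]) to give the cyclobutaniminium triflate F1. Hydrolysis of F1 with aqueous NaHCO3/CH2Cl2 gives cyclobutanone 11, where the route is rejoined without the dechlorination step.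

Step 8 (ozonolysis). Once the enol ether is consumed, ozone may go on to oxidise the four electron-rich bis(benzyloxy)phenyl rings and the benzylic C–H bonds. Methanol may also desilylate 12 back to ketone 11 before cleavage, and the free aldehyde may epimerise at C4 or eliminate the ring oxygen if the work-up turns basic. The fallback uses oxidants that do not touch arenes and sets out from 12. Dihydroxylation of the enol ether with OsO4 (cat.) and N-methylmorpholine N-oxide in acetone/water gives the α-hydroxycyclobutanone F2, whose carbinol configuration is of no consequence. Glycol-type cleavage of F2 with NaIO4 in THF/pH 7 buffer breaks the C3a–C4a bond and returns acid–aldehyde 14.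

Step 4 (ring closure and isomer separation). The closure exerts no control over the C2/C5 relationship, so about half of the material is expected to be lost as the trans isomer. Partial ionisation of the electron-rich benzylic allylic oxyphosphonium may blur the outcome further, the two apolar isomers may be hard to separate, and traces of acid or air may aromatise the product to the furan. The fallback controls the diol configuration with a catalyst and sets out from 5. Oxidation of 5 with activated MnO2 in CH2Cl2 gives the ynedione F3. Double reduction of F3 with (R)-2-methyl-CBS-oxazaborolidine and catecholborane at −78 °C should give predominantly one C2-symmetric ynediol F4, drawn here as (1R,4R); the antipode would serve equally, as 7 is meso. Semihydrogenation of F4 over Pd/CaCO3 poisoned with Pb(OAc)2 gives the (1S,4S,2Z)-enediol F5, which has the same spatial arrangement, the descriptors changing only with the ranking of alkenyl against alkynyl. Mitsunobu closure of F5 (PPh3, DIAD, toluene, −20 °C) with inversion at one centre then gives only the cis dihydrofuran 7.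

Further compounds
F1 | step 5 | N-[2,4-bis[3,4-bis(benzyloxy)phenyl]-3-oxabicyclo[3.2.0]heptan-6-ylidene]-N-methylmethanaminium triflate, racemic | C[N+](C)=C2[C@@H]1[C@H](C2)[C@@H](c3ccc(OCc4ccccc4)c(OCc4ccccc4)c3)O[C@H]1c1ccc(OCc2ccccc2)c(OCc2ccccc2)c1.[O-]S(=O)(=O)C(F)(F)F
F2 | step 8 | 7-hydroxy-2,4-bis[3,4-bis(benzyloxy)phenyl]-3-oxabicyclo[3.2.0]heptan-6-one, carbinol centre undefined, racemic | O=C2[C@@H]1[C@H](C2O)[C@@H](c3ccc(OCc4ccccc4)c(OCc4ccccc4)c3)O[C@H]1c1ccc(OCc2ccccc2)c(OCc2ccccc2)c1
F3 | step 4 | 1,4-bis[3,4-bis(benzyloxy)phenyl]but-2-yne-1,4-dione | O=C(C#CC(=O)c1ccc(OCc2ccccc2)c(OCc2ccccc2)c1)c1ccc(OCc2ccccc2)c(OCc2ccccc2)c1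
F4 | step 4 | (1R,4R)-1,4-bis[3,4-bis(benzyloxy)phenyl]but-2-yne-1,4-diol | O[C@@H](C#C[C@H](O)c1ccc(OCc2ccccc2)c(OCc2ccccc2)c1)c1ccc(OCc2ccccc2)c(OCc2ccccc2)c1
F5 | step 4 | (1S,4S,2Z)-1,4-bis[3,4-bis(benzyloxy)phenyl]but-2-ene-1,4-diol | O[C@@H](/C=C\[C@H](O)c1ccc(OCc2ccccc2)c(OCc2ccccc2)c1)c1ccc(OCc2ccccc2)c(OCc2ccccc2)c1
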